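| flask | substrate | partner | catalyst | target | time |
|---|---|---|---|---|---|
| west | 120 mM | 360 mM | 3.60 mM |  |  |
| south | 72.0 mM | 312 mM | 3.60 mM |  |  |
| north | 120 mM | 360 mM | 11.0 mM |  |  |
| north-west | 120 mM | 360 mM | 3.60 mM | 36.0 mM |  |
| north-east | 40.0 mM | 120 mM | 3.60 mM |  | 56 min |

| run | time / min | [target] / mM |
|---|---|---|
| west run | 2.5 | 6.4 |
| west run | 7.5 | 20.0 |
| west run | 14 | 34.5 |
| west run | 23 | 51.6 |
| west run | 33 | 64.9 |
| west run | 44 | 75.2 |
| west run | 56 | 80.3 |
| south run | 2.5 | 6.2 |
| south run | 7.5 | 18.0 |
| south run | 14 | 31.1 |
| south run | 23 | 45.2 |
| south run | 33 | 57.1 |
| south run | 44 | 63.8 |
| south run | 56 | 68.4 |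
| north run | 2.5 | 21.7 |
| north run | 7.5 | 57.9 |
| north run | 14 | 97.2 |
| north run | 23 | 118.5 |
| north run | 33 | 120.1 |
| north run | 44 | 120.4 |
| north run | 56 | 120.6 |
| north-west run | 2.5 | 42.6 |
| north-west run | 7.5 | 55.7 |
| north-west run | 14 | 71.3 |
| north-west run | 23 | 88.0 |
| north-west run | 33 | 101.6 |
| north-west run | 44 | 110.5 |
| north-west run | 56 | 115.9 |

(standard deviation of a reading: 0.4 mM)

- how the opening rate goes with [catalyst] round the charge of the west run: the exponent of the rate at two percent of substrate gone to target
- the south run starts with 48.0 mM less of substrate and of partner than the west run, and with no target. Compared where both hold the same amount of substrate, once fifteen percent of what the south run was charged with has turned into target, is the south run faster, slower or alike (within a tenth)?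
- target in the north-east run at 56 min, as a share of the substrate charged

- Overall: substrate + partner -> target, with catalyst as catalyst.
- Constant volume, constant temperature.
- Bound and free are read together.
- An order is taken over about fifteen percent of the charge, up and down.

The partner was the account I chose to keep books on, although the west run was charged with 3.00 parts of it to one of substrate, which makes substrate look like the limiting reagent. The first entry came from the substrate side. At 56 min the west run had turned 66.9% of its substrate into target, leaving 33.1% of the charge. Its rate, however, had fallen from 2.56 mM min⁻¹ over the first reading to 0.425 mM min⁻¹ over the last stretch. That is 16.6% of the opening rate, a deeper fall than the substrate's, so I looked beyond substrate for the slowing.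

The second entry cleared the target. The north-west run, charged with target, added 79.9 mM in the same time against 80.3 mM in the west run, so the added target made a difference of 0.400 mM, near the scatter.

The third entry pointed to the partner. At 23 min the west run held 1.14 times the target of the south run, close to the partner ratio of 1.15 and well below the substrate ratio of 1.67.

So I replaced the whole curve by one mean figure. In the west run, target at 56 min over partner charged read 22.3%. I call this the partner share, the fraction of charged partner that has become target by that time at this catalyst charge. The other 77.7% of the partner charge I booked as not having become target at that reading, in whatever form it then stood.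

The north-east run has the same catalyst charge and the same clock, so I applied the share to its partner. That gave 26.8 mM, which is 66.9% of its substrate and stays below the substrate charge. The error I watched for in this mean figure lay at the end of the curve. My reckoning leaves 13.2 mM of substrate in the north-east run at 56 min, less than the 39.7 mM in the west run, and any slackening from that would pull my figure down.

The forecast stood at 1.1, faster and 64%, and closed with “With partner 120 mM, this gives about 25–26 mM, or about 64%.”

The flask gave 67.3% for the north-east run, an order in catalyst of 1.0, and a south run that was faster, at 1.7 times the west rate where substrate matched.

    catalyst + substrate → catalyst-substrate complex (281.4 L mol⁻¹ min⁻¹)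
    catalyst-substrate complex + partner → target + catalyst (11.64 L mol⁻¹ min⁻¹)
    2 partner ⇌ idle reagent dimer, settled at all times (29.20 L mol⁻¹)
    partner → lost reagent (0.1386 min⁻¹)

Free partner's step to lost reagent runs at 0.139 min⁻¹, against 0.0419 min⁻¹ for its step to target with the charged catalyst taken as complex. Put to the south run, the partner share gives 69.6 mM by 56 min, and that run read 68.4 mM.

The runs are calculated from invented constants; the scatter is artificial.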